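What is charged as starting material stays on the count: it is still starting material, it has become target, or protic impurity has taken it, one for one. That last step is our assumption, and the readings test it below.

| setting | noon | midnight | birch | maple |
|---|---|---|---|---|
| starting material | 0.14 M | 0.14 M | 0.14 M | 0.14 M |
| salt in the second phase | 1 equiv | 1 equiv | 1.00 equiv | 1.00 equiv |
| protic impurity | 0.042 M | 0.042 M | 0.0420 M | 0.0420 M |
| spent carrier | 2.5 mol% | 10 mol% | 5 mol% | 5 mol% |
| remark | run made earlier | run made earlier |  |  |
| time |  |  | 50 h | 25 h |
| volume of the second phase over the first |  |  | 1.0 | 1.0 |

| run | time / h | target / % | starting material / % |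
|---|---|---|---|
| noon | 1.50 | 2.4 | 77.1 |
| noon | 5.00 | 6.4 | 61.8 |
| noon | 8.00 | 7.8 | 60.0 |
| noon | 15.0 | 15.8 | 53.5 |
| noon | 20.0 | 20.8 | 49.6 |
| noon | 25.0 | 25.3 | 45.9 |
| midnight | 4.00 | 17.7 | 52.8 |
| midnight | 8.00 | 30.3 | 40.1 |
| midnight | 12.0 | 37.2 | 29.9 |
| midnight | 15.0 | 43.2 | 26.3 |
| midnight | 20.0 | 51.0 | 20.3 |
| midnight | 25.0 | 54.8 | 15.4 |

(readings scatter by 1 percentage point)

- charges count per volume of the first phase; a concentration in a rate is the amount of a species over the volume of its own phase; every rate counts per litre of the first phase
- the earlier runs hold the two phases in the same ratio of volumes as the flask asked about
- a reading or a percentage of target counts all its forms, free or not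

* which of these there is most of at the end, counted by the starting material in it, birch (target / starting material)
* which of these there is most of at the end, counted by the starting material in it, maple (target / starting material)
* how much there is at the end of the one of these that leads, in percent of the starting material charged: birch
* how much there is at the end of the one of these that leads, in percent of the starting material charged: maple

Protic impurity is charged at 0.0420 M against 0.14 M of starting material, so it is the limiting reagent of that loss. Its balance gives one number:

ceiling = 1 − protic impurity / starting material = 70.0%

We call this the ceiling: the share of the charge left for target once the impurity has taken its part.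

Two extreme flasks can be solved in the head. In the first, the impurity takes its share before any target forms, so target plus starting material sits at the ceiling from the start. In the second, the impurity takes nothing, and the sum stays at 100%.

The noon run has the lower loading of the two runs. By 1.50 h its sum has lost 21 percentage points, while target has gained 2.4%. At 25.0 h the noon sum reads 71.2%, and the midnight sum reads 70.2%. Noon's sum still reads above the ceiling at 1.50 h but 68.2% at 5.00 h, so both runs lie close to the first extreme, though not on it. Birch and maple carry a loading between theirs, so we place them there too.

Under the ceiling, we let carrier times time set the progress. Noon has a quarter of midnight's carrier, so its last reading should match midnight at 6.25 h. Noon reads 25.3%, and midnight gives 17.7% at 4.00 h and 30.3% at 8.00 h, which brackets it. Birch and maple have half of midnight's carrier: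

birch: midnight at 25.0 h, target 54.8%, starting material 15.2%

maple: midnight at 12.5 h, target a little above 37.2%, starting material a little below 32.8%

So we expect target to lead in both flasks, narrowly in maple.

The forecast names target at 55% for birch and target at 38% for maple. Its ground: “So about 30% of the starting material is lost quickly, matching the 0.042 M protic impurity (0.3 equiv).” Its figures lie within 0.8 points of the midnight readings we used.

Birch ends with target at 55.7% and starting material at 14.3%. Maple ends with target at 40.1% and starting material at 29.9%. The forecast held.

    spent carrier + salt in the second phase ⇌ fresh carrier + spent salt in the second phase (K = 2.22, k = 15.5 /M/h)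
    starting material + fresh carrier → target + spent carrier (k = 7.13 /M/h)
    starting material + protic impurity → quenched substrate (k = 7.84 /M/h)
    crystals ⇌ target, rate k4*(cs4 - [target]) while solid is left; crystals form when [target] > cs4 (solubility = 2.10 mM, k = 0.604 /h)

Birch's two amounts sum to 70.0%, which is its ceiling, with quenched substrate at 30.0% and protic impurity at 0%. A neighbour of birch is charged with 0.071 M of protic impurity, and the same balance gives:

ceiling = 49.3%

Its quenched substrate stands at 50.7% and its protic impurity at 0%. Its starting material ends at 7.6% and its target at 41.7%.

(The data stem from a simulated flask for substances that don't exist, noise included.)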